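## Retrosynthetic overview

1. Target ← acetylation of the C15 alcohol ← ring D closure: C13–C16 bond by a proposed gold-catalysed γ-selective (vinylogous) Conia-ene reaction of a C9 silyl dienol ether onto the C16≡C17 alkyne.
2. C15–C16 ← chelation-controlled ethynylation of a C15 aldehyde; ring C and the C8 quaternary centre ← catalyst-controlled Diels–Alder reaction of a 2-substituted acrolein with a 1-silyloxybutadiene.
3. C6–C7 ← Hosomi–Sakurai allylation of the acyl oxocarbenium ion from a menthyl lactone acetal (the auxiliary is the leaving group).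
4. Ring A on the lactone ← auxiliary-controlled Diels–Alder reaction of (5S)-5-(d-menthyloxy)butenolide with a 2-silyloxypentadiene, then C4 methylation, C10 oxygenation and removal of the C1 oxygen.
5. Ring order: lactone (purchased) → ring A → ring C → ring D (bicyclo[3.2.1]octenone).

Assumption and convention: atom labels C1–C20 are ent-kaurane positions (ring A = C1–C5 and C10; lactone C19(=O)–O–C6; C7 methylene; ring C = C8, C9, C11–C14; bridge C15–C16; C17 exocyclic CH2; C18 and C20 methyls), and butenolide 3 is taken as purchased (otherwise one step from 5-hydroxyfuran-2(5H)-one and (+)-menthol).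

## Route

Step 1
Reactants: 1 pent-1-en-3-one
Product: 2 (3Z)-3-(tert-butyldimethylsilyloxy)penta-1,3-diene
Conditions: TBSOTf, Et3N, Et2O, 0 °C
Reagents that add atoms: tert-butyldimethylsilyl trifluoromethanesulfonate, CC(C)(C)[Si](C)(C)OS(=O)(=O)C(F)(F)F
Why: Soft enolisation (silyl triflate and amine) of the ethyl ketone gives the 2-silyloxydiene with the methyl group trans to the vinyl group, and this geometry is erased later.

Step 2
Reactants: 3 (5S)-5-(d-menthyloxy)furan-2(5H)-one; 2 (3Z)-3-(tert-butyldimethylsilyloxy)penta-1,3-diene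
Product: 4 cis-fused menthyl lactone acetal carrying the C1=C2 TBS enol ether (H at C4 and C5 cis; C10 methyl syn to C6)
Conditions: PhMe, 120 °C, sealed tube
Reagents that add atoms: none
Why: Thermal Diels–Alder reaction in which the nucleophilic methyl-bearing diene terminus bonds to the butenolide β-carbon (C5–C10) and the diene adds endo and anti to the menthyloxy group, which sets C4 and C5 (cis fusion) in the absolute sense fixed by the auxiliary.

Step 3
Reactants: 4 cis-fused menthyl lactone acetal carrying the C1=C2 TBS enol ether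
Product: 6 C4-methyl C1-ketone lactone acetal, via C4-methylated silyl enol ether 5 (not isolated)
Conditions: LiN(i-Pr)2, THF, −78 °C; MeI, DMPU; then Bu4NF, AcOH, THF, 0 °C
Reagents that add atoms: iodomethane, CI
Why: Lactone enolate alkylation in which methyl iodide enters on the convex face of the cis-fused bicycle (the face the C4 hydrogen occupied), creating the C4 quaternary centre with C19 and C6 cis, after which fluoride unmasks the C1 ketone.

Step 4
Reactants: 6 C4-methyl C1-ketone lactone acetal
Product: 8 C10 TBS-oxy C1-ketone lactone acetal, via C1=C10 TBS enol ether 7 (not isolated)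
Conditions: KH, THF, rt (equilibration); TBSCl; then DMDO, acetone/CH2Cl2, −40 °C to rt
Reagents that add atoms: tert-butyldimethylsilyl chloride, CC(C)(C)[Si](C)(C)Cl; dimethyldioxirane, CC1(C)OO1
Why: Rubottom oxidation in which the equilibrated, more substituted enolate is O-silylated, DMDO epoxidises the C1=C10 enol ether on the convex face away from the lactone ring, and 1,4-silyl shift leaves the C10 tertiary silyl ether with oxygen anti to C6 and methyl syn to C6.

Step 5
Reactants: 8 C10 TBS-oxy C1-ketone lactone acetal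
Product: 9 C1=C2 enol triflate
Conditions: KN(SiMe3)2, THF, −78 °C; PhNTf2
Reagents that add atoms: N-phenylbis(trifluoromethanesulfonimide), O=S(=O)(N(c1ccccc1)S(=O)(=O)C(F)(F)F)C(F)(F)F
Why: Kinetic enolate O-triflation that can only occur toward C2 because C10 is now quaternary, with no stereocentre touched.

Step 6
Reactants: 9 C1=C2 enol triflate
Product: 10 ring A menthyl lactone acetal (C10 TBS ether; C1 and C2 as CH2)
Conditions: H2 (1 atm), PtO2, NaOAc, EtOH, rt
Reagents that add atoms: none
Why: Catalytic hydrogenolysis and hydrogenation of the enol triflate deletes the C1 oxygen that was needed only to direct the C10 oxygenation, without affecting any stereocentre.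

Step 7
Reactants: 10 ring A menthyl lactone acetal; 11 2-[(trimethylsilyl)methyl]prop-2-en-1-yl acetate
Product: 12 C6 2-(acetoxymethyl)allyl lactone
Conditions: TMSOTf (0.2 equiv), CH2Cl2, −78 to −40 °C
Reagents that add atoms: none
Why: Hosomi–Sakurai allylation in which silylation of the exocyclic acetal oxygen gives a cyclic acyl oxocarbenium ion that the allylsilane attacks on the convex face anti to the C10 carbon on C5, so C7 takes the place of the menthyloxy group and sets C6.

Step 8
Reactants: 12 C6 2-(acetoxymethyl)allyl lactone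
Product: 13 allylic alcohol
Conditions: K2CO3 (cat.), MeOH, 0 °C
Reagents that add atoms: none
Why: Base-catalysed transesterification removes the primary allylic acetate while the hindered γ-lactone and the tertiary silyl ether survive.

Step 9
Reactants: 13 allylic alcohol
Product: 14 2-substituted acrolein (C15 aldehyde on C8=C14)
Conditions: TEMPO (cat.), PhI(OAc)2, CH2Cl2, rt
Reagents that add atoms: none
Why: Oxoammonium (TEMPO) oxidation of the primary allylic alcohol stops cleanly at the enal.

Step 10
Reactants: 15 (E)-but-2-enal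
Product: 16 (1E)-1-(triethylsilyloxy)buta-1,3-diene
Conditions: TESOTf, Et3N, Et2O, 0 °C
Reagents that add atoms: triethylsilyl trifluoromethanesulfonate, CC[Si](CC)(CC)OS(=O)(=O)C(F)(F)F
Why: Soft γ-enolisation of crotonaldehyde gives the 1-silyloxydiene.

Step 11
Reactants: 14 2-substituted acrolein; 16 (1E)-1-(triethylsilyloxy)buta-1,3-diene
Product: 18 ring C hydroxy aldehyde (C9 OH; C11=C12; C15 aldehyde on quaternary C8), via TES-protected cycloadduct 17 (not isolated)
Conditions: (R)-3,3-diphenyl-1-(o-tolyl)tetrahydropyrrolo[1,2-c][1,3,2]oxazaborole·HNTf2 (20 mol %), CH2Cl2, −78 °C; then 1 M HCl, THF, 0 °C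
Reagents that add atoms: none
Why: Catalytic enantioselective Diels–Alder reaction in which the oxygenated diene terminus bonds to C8 ("ortho" rule) and the (R)-oxazaborolidinium-bound s-trans enal is expected, by the usual formyl C–H···O model, to be attacked on the Re face of C8, setting the quaternary centre by catalyst control, while the C9 configuration is irrelevant because it is oxidised next.

Step 12
Reactants: 18 ring C hydroxy aldehyde
Product: 19 ring C keto aldehyde (C9 enone; C15 aldehyde)
Conditions: Dess–Martin periodinane, NaHCO3, CH2Cl2, 0 °C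
Reagents that add atoms: none
Why: Dess–Martin oxidation of the allylic alcohol gives the enone and removes the C9 stereocentre.

Step 13
Reactants: 19 ring C keto aldehyde
Product: 20 C15 propargylic alcohol
Conditions: HC≡CMgBr, CH2Cl2/THF, −78 °C
Reagents that add atoms: ethynylmagnesium bromide, C#C[Mg]Br
Why: Chelation-controlled Grignard addition in which magnesium bridges the C9 and C15 carbonyl oxygens and the acetylide attacks the aldehyde face anti to the C7 chain, setting C15 with its oxygen syn to C9.

Step 14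
Reactants: 20 C15 propargylic alcohol
Product: 21 bis-TES silyl dienol ether (C9=C11 and C12=C13; C15 OTES)
Conditions: TESOTf (2.5 equiv), Et3N, CH2Cl2, −78 to 0 °C
Reagents that add atoms: triethylsilyl trifluoromethanesulfonate, CC[Si](CC)(CC)OS(=O)(=O)C(F)(F)F
Why: Soft enolisation that, with no α′-hydrogen on quaternary C8, deprotonates C13 to give the linear 1-silyloxy-1,3-diene while the C15 alcohol is silylated, which also prevents retro-aldol cleavage.

Step 15
Reactants: 21 bis-TES silyl dienol ether
Product: 23 15-deacetyl target (C15 and C10 diol), via bicyclic bis-silyl ether 22 (not isolated)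
Conditions: [(2-biphenylyl)(t-Bu)2P]Au(NCMe)SbF6 (5 mol %), CH2Cl2/MeOH 10:1, 0 °C to rt; then HF·pyridine, THF, rt
Reagents that add atoms: none
Why: Proposed new method: a gold-catalysed vinylogous (γ-selective) Conia-ene cyclisation in which the cationic monovalent gold complex activates the terminal alkyne, the γ-carbon C13 of the silyl dienol ether (largest HOMO coefficient, held 1,3 to the propargylic arm on C8) attacks the internal alkyne carbon 5-exo-dig to form C13–C16 and the C13 bridgehead stereocentre (fixed by the cis tether), and methanol protodeaurates the vinylgold to the exocyclic methylene and desilylates the oxocarbenium to the conjugated enone, the closest known reaction type being the gold-catalysed 5-exo-dig carbocyclisation of simple silyl enol ethers onto alkynes through their α-carbon; HF·pyridine then removes both remaining silyl ethers.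

Step 16
Reactants: 23 15-deacetyl target
Product: 24 CNP0172716.1
Conditions: Ac2O, pyridine, DMAP (cat.), CH2Cl2, 0 °C
Reagents that add atoms: acetic anhydride, CC(=O)OC(C)=O
Why: Nucleophile-catalysed acylation acetylates the secondary allylic C15 alcohol selectively over the hindered tertiary C10 alcohol.

## Compound list

1 | pent-1-en-3-one | C=CC(=O)CC | starting material
2 | (3Z)-3-(tert-butyldimethylsilyloxy)penta-1,3-diene | C=C/C(=C/C)O[Si](C)(C)C(C)(C)C | intermediate
3 | (5S)-5-{[(1S,2R,5S)-2-isopropyl-5-methylcyclohexyl]oxy}furan-2(5H)-one | CC(C)[C@H]1CC[C@H](C)C[C@@H]1O[C@H]2OC(=O)C=C2 | starting material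
4 | Diels–Alder adduct: cis-fused menthyl lactone acetal, C1=C2 TBS enol ether, H at C4, C10 methyl syn to C6, O-menthyl anti to ring A | CC(C)[C@H]1CC[C@H](C)C[C@@H]1O[C@H]2OC(=O)[C@@H]3CC=C(O[Si](C)(C)C(C)(C)C)[C@H](C)[C@H]23 | intermediate
5 | C4-methylated silyl enol ether (methyl on the convex face) | CC(C)[C@H]1CC[C@H](C)C[C@@H]1O[C@H]2OC(=O)[C@]3(C)CC=C(O[Si](C)(C)C(C)(C)C)[C@H](C)[C@H]23 | intermediate
6 | C4-methyl C1-ketone lactone acetal | CC(C)[C@H]1CC[C@H](C)C[C@@H]1O[C@H]2OC(=O)[C@]3(C)CCC(=O)[C@H](C)[C@H]23 | intermediate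
7 | C1=C10 TBS enol ether | CC(C)[C@H]1CC[C@H](C)C[C@@H]1O[C@H]2OC(=O)[C@]3(C)CCC(O[Si](C)(C)C(C)(C)C)=C(C)[C@H]23 | intermediate
8 | C10 TBS-oxy C1-ketone lactone acetal (C10 oxygen anti to C6) | CC(C)[C@H]1CC[C@H](C)C[C@@H]1O[C@H]2OC(=O)[C@]3(C)CCC(=O)[C@@](C)(O[Si](C)(C)C(C)(C)C)[C@H]23 | intermediate
9 | C1=C2 enol triflate | CC(C)[C@H]1CC[C@H](C)C[C@@H]1O[C@H]2OC(=O)[C@]3(C)CC=C(OS(=O)(=O)C(F)(F)F)[C@@](C)(O[Si](C)(C)C(C)(C)C)[C@H]23 | intermediate
10 | ring A menthyl lactone acetal (C10 TBS ether) | CC(C)[C@H]1CC[C@H](C)C[C@@H]1O[C@H]2OC(=O)[C@]3(C)CCC[C@@](C)(O[Si](C)(C)C(C)(C)C)[C@H]23 | intermediate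
11 | 2-[(trimethylsilyl)methyl]prop-2-en-1-yl acetate | C=C(C[Si](C)(C)C)COC(C)=O | starting material
12 | C6 2-(acetoxymethyl)allyl lactone (C7 anti to ring A) | C=C(COC(C)=O)C[C@H]2OC(=O)[C@]3(C)CCC[C@@](C)(O[Si](C)(C)C(C)(C)C)[C@H]23 | intermediate
13 | allylic alcohol | C=C(CO)C[C@H]2OC(=O)[C@]3(C)CCC[C@@](C)(O[Si](C)(C)C(C)(C)C)[C@H]23 | intermediate
14 | 2-substituted acrolein (C15 aldehyde, C8=C14) | C=C(C=O)C[C@H]2OC(=O)[C@]3(C)CCC[C@@](C)(O[Si](C)(C)C(C)(C)C)[C@H]23 | intermediate
15 | (E)-but-2-enal | C/C=C/C=O | starting material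
16 | (1E)-1-(triethylsilyloxy)buta-1,3-diene | C=C/C=C/O[Si](CC)(CC)CC | intermediate
17 | TES-protected cycloadduct (C9 OTES cis to the C15 aldehyde) | C1C=C[C@H](O[Si](CC)(CC)CC)[C@@](C[C@H]2OC(=O)[C@]3(C)CCC[C@@](C)(O[Si](C)(C)C(C)(C)C)[C@H]23)(C1)C=O | intermediate
18 | ring C hydroxy aldehyde | C1C=C[C@H](O)[C@@](C[C@H]2OC(=O)[C@]3(C)CCC[C@@](C)(O[Si](C)(C)C(C)(C)C)[C@H]23)(C1)C=O | intermediate
19 | ring C keto aldehyde (6-formyl-6-alkylcyclohex-2-enone) | C1C=CC(=O)[C@@](C[C@H]2OC(=O)[C@]3(C)CCC[C@@](C)(O[Si](C)(C)C(C)(C)C)[C@H]23)(C1)C=O | intermediate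
20 | C15 propargylic alcohol | C1C=CC(=O)[C@@](C[C@H]2OC(=O)[C@]3(C)CCC[C@@](C)(O[Si](C)(C)C(C)(C)C)[C@H]23)(C1)[C@H](O)C#C | intermediate
21 | bis-TES silyl dienol ether | C1=CC=C(O[Si](CC)(CC)CC)[C@@](C[C@H]2OC(=O)[C@]3(C)CCC[C@@](C)(O[Si](C)(C)C(C)(C)C)[C@H]23)(C1)[C@H](O[Si](CC)(CC)CC)C#C | intermediate
22 | bicyclic bis-silyl ether (bicyclo[3.2.1]octenone; C15 OTES, C10 OTBS) | C=C1[C@@H]2C=CC(=O)[C@@](C[C@H]3OC(=O)[C@]4(C)CCC[C@@](C)(O[Si](C)(C)C(C)(C)C)[C@H]34)(C2)[C@@H]1O[Si](CC)(CC)CC | intermediate
23 | 15-deacetyl target (diol) | C=C1[C@@H]2C=CC(=O)[C@@](C[C@H]3OC(=O)[C@]4(C)CCC[C@@](C)(O)[C@H]34)(C2)[C@@H]1O | intermediate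
24 | CNP0172716.1 | C=C1[C@@H]2C=CC(=O)[C@@](C[C@H]3OC(=O)[C@]4(C)CCC[C@@](C)(O)[C@H]34)(C2)[C@@H]1OC(C)=O | target

## Step count and risks

Total steps: 16. Longest linear sequence: 15 steps (1 → 2 → 4 → 6 → 8 → 9 → 10 → 12 → 13 → 14 → 18 → 19 → 20 → 21 → 23 → 24).

Step 15 (proposed new gold-catalysed vinylogous Conia-ene reaction). The cyclisation could go through the α-carbon C11 instead of C13, or the dienol ether could simply be protodesilylated. The fallback uses known radical chemistry: it sets out from 21 and comes back at 22. MeLi (2.2 equiv, THF, −78 °C) cleaves the dienol silyl ether, and kinetic quench of the lithium dienolate with AcOH gives the deconjugated ketone F5 (C12=C13). Bu3SnH and AIBN in benzene at 80 °C add a stannyl radical to the alkyne terminus; the resulting C16 vinyl radical closes 5-exo onto C13 to give the vinylstannane F6. Protodestannylation (TsOH·H2O, CH2Cl2, −20 °C) gives the saturated ketone F7, and dehydrogenation with 2-iodoxybenzoic acid (DMSO, 70 °C) restores the C11=C12 enone to give 22, which is desilylated as in step 15.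

Step 11 (catalyst-controlled Diels–Alder reaction setting C8). The acid-labile silyloxydiene may decompose under the strongly acidic boron catalyst, or the facial selectivity on this chiral enal may be poor. The fallback moves stereocontrol from the catalyst to the diene: it sets out from 14 and comes back at 18. Enal 14 is combined with (E)-buta-1,3-dien-1-yl (R)-2-methoxy-2-phenylacetate (BF3·OEt2, CH2Cl2, −78 °C) to give the mandelate cycloadduct F4; the enantiomeric mandelate is used if the other C8 epimer predominates. K2CO3 in MeOH then cleaves the ester to give 18.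

Step 4 (Rubottom oxidation through the thermodynamic enol ether). Enolisation toward C10 may be incomplete, giving regioisomers. The fallback makes the enolisation regiospecific: it sets out from 4 and comes back at 9. Compound 4 is methylated as in step 3 but worked up without fluoride so that 5 is isolated. Pd(OAc)2 in MeCN (Saegusa–Ito oxidation) gives the cyclohexenone F1, in which only C10–H can be removed. LiN(SiMe3)2 and TBSCl give the cross-conjugated silyl dienol ether F2, and DMDO gives the silyloxy enone F3. Conjugate reduction with LiBH(s-Bu)3 and trapping of the enolate with PhNTf2 returns enol triflate 9.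

Further compounds
F1 | step 4 | cyclohexenone (C1 ketone, C2=C3, C4 methyl, H at C10) | CC(C)[C@H]1CC[C@H](C)C[C@@H]1O[C@H]2OC(=O)[C@]3(C)C=CC(=O)[C@H](C)[C@H]23
F2 | step 4 | cross-conjugated silyl dienol ether (C1=C10 TBS enol ether, C2=C3) | CC(C)[C@H]1CC[C@H](C)C[C@@H]1O[C@H]2OC(=O)[C@]3(C)C=CC(O[Si](C)(C)C(C)(C)C)=C(C)[C@H]23
F3 | step 4 | silyloxy enone (C10 OTBS, C1 ketone, C2=C3) | CC(C)[C@H]1CC[C@H](C)C[C@@H]1O[C@H]2OC(=O)[C@]3(C)C=CC(=O)[C@@](C)(O[Si](C)(C)C(C)(C)C)[C@H]23
F4 | step 11 | mandelate cycloadduct (C9 (R)-2-methoxy-2-phenylacetate, C15 aldehyde) | C1C=C[C@H](OC(=O)[C@H](OC)c4ccccc4)[C@@](C[C@H]2OC(=O)[C@]3(C)CCC[C@@](C)(O[Si](C)(C)C(C)(C)C)[C@H]23)(C1)C=O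
F5 | step 15 | deconjugated ketone (C9 ketone, C12=C13, C15 OTES, terminal alkyne) | C1=CCC(=O)[C@@](C[C@H]2OC(=O)[C@]3(C)CCC[C@@](C)(O[Si](C)(C)C(C)(C)C)[C@H]23)(C1)[C@H](O[Si](CC)(CC)CC)C#C
F6 | step 15 | vinylstannane (C17 tributylstannyl bicyclo[3.2.1]octanone, alkene geometry mixture) | CCCC[Sn](CCCC)(CCCC)C=C1[C@@H]2CCC(=O)[C@@](C[C@H]3OC(=O)[C@]4(C)CCC[C@@](C)(O[Si](C)(C)C(C)(C)C)[C@H]34)(C2)[C@@H]1O[Si](CC)(CC)CC
F7 | step 15 | saturated ketone (11,12-dihydro analogue of 22) | C=C1[C@@H]2CCC(=O)[C@@](C[C@H]3OC(=O)[C@]4(C)CCC[C@@](C)(O[Si](C)(C)C(C)(C)C)[C@H]34)(C2)[C@@H]1O[Si](CC)(CC)CC
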